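**Retrosynthetic overview**

1. Locants: ketone unit C1–C8a (ring A = benzene C4a–C8a with 5-OH, 6-Cl; ring B = C1–C4 with ketal C1, oxirane C2/C3, ketone C4); carbinol unit C1′–C8a′ (ring C = benzene with 5′-OH, 6′-Cl, 8′-O; ring D = C1′–C4′ with oxirane C2′/C3′, carbinol C4′); ring E = C1–O–C1′–C8–C8a; ring F = 1,3-dioxine C1–O–C8′–C8a′–C1′–O.
2. Endgame: both oxiranes and the C4′ carbinol go back to bis-enone 22 (ring B enone to nucleophilic epoxidation; ring D dienone to carbinol, silyl ether, dioxirane epoxidation), and 22 to cage 19 by oxidation and dehydrogenation of ring D.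
3. Key disconnection: rings D, E and F of 19 open in one operation to the flat, achiral bis-quinone 14 and enol ether 15. The forward sequence is a vinylquinone Diels–Alder reaction (C2′–C3′ and C4′–C4a′), tautomerisation to an ortho-quinone methide, and capture by the C1 quinone carbonyl (C1′–O and C1–O–C8′).
4. Enabling feature: ring C carries oxygen para at C5′ and C8′, and the O-substituted benzylic C1′ sits ortho to O8′. Ring C is therefore a masked 2-(1-arylvinyl)benzoquinone whose C4a′=C8a′ and C1′=C2′ bonds form a diene and whose cycloadduct is an ortho-quinone methide at O8′/C1′; the C1 carbonyl of ring B, peri to C8, supplies the oxygen for C1′ and takes O8′ on carbon.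
5. 14 comes from 1,1-diarylethylene 12 by double oxidative demethylation, and 12 from naphthyl bromide 6 and acetophenone 8. Ring order: A/B (aromatised from tetralone 1) and C (bought) first, then D, E and F together in step 9, then the two oxiranes.

Key step: step 9

Assumption: the sense of induction of the chiral phosphoric acid in step 9 cannot be derived on paper; the catalyst is defined as the antipode that gives the cage enantiomer shown.

**Route**

Step 1
Reactants: 1 5,8-dimethoxy-3,4-dihydronaphthalen-1(2H)-one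
Product: 2 2-bromo-5,8-dimethoxy-3,4-dihydronaphthalen-1(2H)-one (racemic)
Conditions: CuBr2 (2.1 equiv), EtOAc/CHCl3 (1:1), reflux
Reagents that add atoms: CuBr2, Br[Cu]Br
Why: α-Bromination of an aryl ketone through its copper enolate is selective for C2 over the dimethoxyarene ring; the C2 stereocenter forms racemic and is erased in step 2.

Step 2
Reactants: 2 2-bromo-5,8-dimethoxy-3,4-dihydronaphthalen-1(2H)-one
Product: 3 5,8-dimethoxynaphthalen-1-ol
Conditions: LiBr, Li2CO3, DMF, 120 °C
Reagents that add atoms: none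
Why: Base-mediated dehydrobromination gives the naphthalen-1(4H)-one, which should tautomerise at once to the naphthol (aromatisation-driven elimination).

Step 3
Reactants: 3 5,8-dimethoxynaphthalen-1-ol
Product: 5 4-bromo-2-chloro-5,8-dimethoxynaphthalen-1-ol, via 4-bromo-5,8-dimethoxynaphthalen-1-ol 4 (not isolated)
Conditions: N-bromosuccinimide (1.0 equiv), MeCN, −20 °C; then N-chlorosuccinimide (1.05 equiv), 0 °C → rt
Reagents that add atoms: N-bromosuccinimide, O=C1CCC(=O)N1Br; N-chlorosuccinimide, O=C1CCC(=O)N1Cl
Why: Two electrophilic aromatic halogenations directed by the free naphthol: N-bromosuccinimide in acetonitrile should take the para position C4, and N-chlorosuccinimide then has only the ortho position C2 left on the activated ring.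

Step 4
Reactants: 5 4-bromo-2-chloro-5,8-dimethoxynaphthalen-1-ol
Product: 6 1-bromo-3-chloro-5,8-dimethoxy-4-(methoxymethoxy)naphthalene
Conditions: MeOCH2Cl, i-Pr2NEt, CH2Cl2, 0 °C → rt
Reagents that add atoms: chloromethyl methyl ether, COCCl
Why: O-Alkylation of the naphthol (methoxymethyl ether formation) masks the acidic OH before the bromine–lithium exchange.

Step 5
Reactants: 7 2-chloro-1,4-dimethoxybenzene
Product: 8 1-(4-chloro-2,5-dimethoxyphenyl)ethan-1-one
Conditions: AcCl, AlCl3, CH2Cl2, 0 °C
Reagents that add atoms: acetyl chloride, CC(Cl)=O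
Why: Friedel–Crafts acylation should occur para to chlorine and ortho to a methoxy group, the position at which this arene takes electrophiles.

Step 6
Reactants: 6 1-bromo-3-chloro-5,8-dimethoxy-4-(methoxymethoxy)naphthalene; 8 1-(4-chloro-2,5-dimethoxyphenyl)ethan-1-one
Product: 12 1-chloro-4-{1-[3-chloro-5,8-dimethoxy-4-(methoxymethoxy)naphthalen-1-yl]ethenyl}-2,5-dimethoxybenzene, via aryllithium 9 (not isolated), via arylcerium dichloride 10 (not isolated), via tertiary carbinol 11 (not isolated)
Conditions: n-BuLi, THF, −78 °C; CeCl3, −78 °C; 8, −78 → 0 °C; then 1 M HCl, rt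
Reagents that add atoms: none
Why: Bromine–lithium exchange outruns attack on the aryl chloride or the acetal, the organocerium reagent adds 1,2 to the enolisable ketone without deprotonating it, and the doubly benzylic tertiary carbinol loses water by acid-catalysed E1 elimination on work-up; its stereocenter is racemic and disappears.

Step 7
Reactants: 12 1-chloro-4-{1-[3-chloro-5,8-dimethoxy-4-(methoxymethoxy)naphthalen-1-yl]ethenyl}-2,5-dimethoxybenzene
Product: 13 6-chloro-8-[1-(4-chloro-3,6-dioxocyclohexa-1,4-dien-1-yl)ethenyl]-5-(methoxymethoxy)naphthalene-1,4-dione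
Conditions: (NH4)2Ce(NO3)6 (4.5 equiv), MeCN/H2O (3:1), 0 °C
Reagents that add atoms: water, O
Why: Oxidative demethylation of para-dimethoxyarenes by tetravalent cerium should convert both such rings into quinones, while the ring bearing the single acetal oxygen cannot become a quinone.

Step 8
Reactants: 13 6-chloro-8-[1-(4-chloro-3,6-dioxocyclohexa-1,4-dien-1-yl)ethenyl]-5-(methoxymethoxy)naphthalene-1,4-dione
Product: 14 6-chloro-8-[1-(4-chloro-3,6-dioxocyclohexa-1,4-dien-1-yl)ethenyl]-5-hydroxynaphthalene-1,4-dione
Conditions: CF3CO2H, CH2Cl2, 0 °C → rt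
Reagents that add atoms: none
Why: Acid-catalysed cleavage of the methoxymethyl acetal, assisted by the peri carbonyl, frees the C5 phenol, which is needed unprotected in step 12.

Step 9
Reactants: 14 6-chloro-8-[1-(4-chloro-3,6-dioxocyclohexa-1,4-dien-1-yl)ethenyl]-5-hydroxynaphthalene-1,4-dione; 15 trimethyl(vinyloxy)silane
Product: 19 cage enone diol (rings D E F closed; C4′ carbinol as both epimers), via Diels-Alder adduct 16 (not isolated), via ortho-quinone methide 17 (not isolated), via cage silyl ether 18 (not isolated)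
Conditions: 15 (5 equiv), 3,3′-bis(2,4,6-triisopropylphenyl)-1,1′-binaphthyl-2,2′-diyl hydrogen phosphate (10 mol %, used as whichever enantiomer delivers 19), toluene, 4 Å molecular sieves, −20 °C → rt; then aqueous citric acid, THF, 0 °C
Reagents that add atoms: none
Why: Proposed new method: The acid hydrogen-bonds the chlorobenzoquinone of 14, whose C4a′=C8a′ bond and exocyclic C1′=C2′ bond form an electron-poor s-cis diene, and enol ether 15 adds across C2′ and C4a′ in an inverse-electron-demand vinylquinone Diels–Alder reaction (intermolecular [4+2] closure of ring D; new bonds C2′–C3′ and C4′–C4a′) to give isoquinone methide 16. Acid-mediated transfer of the C4a′ proton to O5′ gives ortho-quinone methide 17 (O8′=C8′–C8a′=C1′), in which ring D holds C2′ trans and the C8 aryl group cis to the C8′ carbonyl, so a 1,5-hydrogen shift to a styrene is impossible and the peri C1 carbonyl of the naphthoquinone is stacked on the heterodiene; an intramolecular oxa-[4+2] addition of this C=O (C1′–O bond by 5-exo-trig closure of ring E, O8′–C1 bond by 6-endo-trig closure of ring F) aromatises ring C and gives 18. The closest known reaction types are the vinylquinone Diels–Alder reaction in which water intercepts the isoquinone methide and the phosphoric-acid-catalysed enantioselective oxa-[4+2] cycloadditions and oxa-Michael additions of ortho-quinone methides; a ketone oxygen as internal 2π partner and catalyst control of such a cage closure are not known. C1′ and C1 arise together: their relative configuration is dictated by the bridging geometry of rings E and F and their absolute configuration by the chiral phosphate hydrogen-bonded to O8′ of 17, which selects the face on which the twisted naphthoquinone carbonyl closes, while C4′ forms without control (both epimers, converging in step 11) and C4a′ of 16 is lost again. The step needs regioselectivity in the cycloaddition, secured because the nucleophilic CH2 of 15 bonds to the unhindered terminus C2′ where the developing charge at C1′ is stabilised by both quinone units; chemoselectivity over Michael addition to quinone CH positions, secured by the modest nucleophilicity of a simple enol ether at low temperature; and cage closure in preference to aromatisation of ring D, secured by the cis aryl geometry.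

Step 10
Reactants: 19 cage enone diol
Product: 20 cage enone C5′ silyl ether (C5′–OSiMe2t-Bu; C4′–OH; C5–OH)
Conditions: t-BuMe2SiCl (1.1 equiv), imidazole, DMF, 0 °C
Reagents that add atoms: tert-butyldimethylsilyl chloride, CC(C)(C)[Si](C)(C)Cl
Why: Chemoselective silylation: the free C5′ phenol should react much faster than the hindered secondary C4′ alcohol (as in phenol-selective silylation of estradiol-type diols) and than the C5 phenol, which is locked in a hydrogen bond to the C4 carbonyl.

Step 11
Reactants: 20 cage enone C5′ silyl ether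
Product: 22 cage bis-enone (ring B and ring D enones; C5′–OSiMe2t-Bu; C5–OH), via ring D ketone 21 (not isolated)
Conditions: 2-iodoxybenzoic acid (4 equiv), DMSO, 75 °C
Reagents that add atoms: none
Why: 2-Iodoxybenzoic acid first oxidises the C4′ carbinol (both epimers converge) and then dehydrogenates the aryl ketone through its enol to the enone, a one-pot alcohol-to-enone oxidation known for chromanones and 4,4-disubstituted tetralones; the quaternary C1′ prevents aromatisation.

Step 12
Reactants: 22 cage bis-enone
Product: 23 ring D allylic alcohol (C4′–OH anti to the C1′–O bridge)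
Conditions: NaBH4 (1.1 equiv), MeOH/CH2Cl2 (1:1), −78 → −40 °C; AcOH quench at −78 °C
Reagents that add atoms: none
Why: Chemo- and diastereoselective 1,2-reduction: under the basic borohydride conditions the ring B ketone is shielded as the conjugated C5 phenoxide (a vinylogous carboxylate) while the ring D ketone with its silylated peri oxygen stays electrophilic, and hydride should add to C4′ on the face syn to the C1′–O bond (the electrostatic preference of 4-alkoxy-4-aryl cyclohexadienones, also the face remote from ring A), placing the new OH anti to that oxygen as in the target.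

Step 13
Reactants: 23 ring D allylic alcohol
Product: 24 C4′/C5′ bis(silyl ether)
Conditions: t-BuMe2SiOSO2CF3 (1.2 equiv), 2,6-lutidine, CH2Cl2, −78 °C
Reagents that add atoms: tert-butyldimethylsilyl trifluoromethanesulfonate, CC(C)(C)[Si](C)(C)OS(=O)(=O)C(F)(F)F
Why: Silyl triflate silylation of the hindered secondary alcohol removes the hydroxyl directing effect before epoxidation (a silyl shift from O5′ to O4′ during step 12 would be repaired here, since both oxygens end silylated).

Step 14
Reactants: 24 C4′/C5′ bis(silyl ether)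
Product: 25 ring D epoxide (oxirane oxygen syn to the C1′–O bridge)
Conditions: dimethyldioxirane (acetone solution), CH2Cl2, 0 °C → rt
Reagents that add atoms: dimethyldioxirane, CC1(C)OO1
Why: Electrophilic epoxidation with a dioxirane attacks only the ring D alkene (the ring B enone is inert) and should deliver oxygen to the face anti to the bulky C4′ silyl ether, which is also the convex face syn to the C1′–O bridge (the other face is screened by ring A), setting C2′ and C3′.

Step 15
Reactants: 25 ring D epoxide
Product: 26 bis-epoxide bis(silyl ether)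
Conditions: t-BuOOH, 1,8-diazabicyclo[5.4.0]undec-7-ene (DBU), CH2Cl2, 0 °C
Reagents that add atoms: tert-butyl hydroperoxide, CC(C)(C)OO
Why: Weitz–Scheffer nucleophilic epoxidation: tert-butylperoxide should add to C2 of the ring B enone from the convex face anti to the C1–O–C8′ bond (ring C blocks the other face) and the enolate closes the oxirane, setting C2 and C3 as in related peri-hydroxy naphthalenone spiroketals.

Step 16
Reactants: 26 bis-epoxide bis(silyl ether)
Product: 27 target CNP0289684.3
Conditions: Bu4NF, AcOH, THF, 0 °C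
Reagents that add atoms: none
Why: Buffered fluoride cleaves the aryl and the alkyl silyl ether (Si–F bond formation) without touching the oxiranes, the ketal or the base-sensitive epoxy ketone.

**Compound list**

1 | 5,8-dimethoxy-3,4-dihydronaphthalen-1(2H)-one | COc1ccc(OC)c2C(=O)CCCc12 | starting material
2 | 2-bromo-5,8-dimethoxy-3,4-dihydronaphthalen-1(2H)-one (racemic) | COc1ccc(OC)c2C(=O)C(Br)CCc12 | intermediate
3 | 5,8-dimethoxynaphthalen-1-ol | COc1ccc(OC)c2c(O)cccc12 | intermediate
4 | 4-bromo-5,8-dimethoxynaphthalen-1-ol (not isolated) | COc1ccc(OC)c2c(O)ccc(Br)c12 | intermediate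
5 | 4-bromo-2-chloro-5,8-dimethoxynaphthalen-1-ol | COc1ccc(OC)c2c(O)c(Cl)cc(Br)c12 | intermediate
6 | 1-bromo-3-chloro-5,8-dimethoxy-4-(methoxymethoxy)naphthalene | COCOc1c(Cl)cc(Br)c2c(OC)ccc(OC)c12 | intermediate
7 | 2-chloro-1,4-dimethoxybenzene | COc1ccc(OC)c(Cl)c1 | starting material
8 | 1-(4-chloro-2,5-dimethoxyphenyl)ethan-1-one | CC(=O)c1cc(OC)c(Cl)cc1OC | intermediate
9 | [3-chloro-5,8-dimethoxy-4-(methoxymethoxy)naphthalen-1-yl]lithium (not isolated) | [Li]c1cc(Cl)c(OCOC)c2c(OC)ccc(OC)c12 | intermediate
10 | dichloro[3-chloro-5,8-dimethoxy-4-(methoxymethoxy)naphthalen-1-yl]cerium (not isolated) | Cl[Ce](Cl)c1cc(Cl)c(OCOC)c2c(OC)ccc(OC)c12 | intermediate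
11 | 1-[3-chloro-5,8-dimethoxy-4-(methoxymethoxy)naphthalen-1-yl]-1-(4-chloro-2,5-dimethoxyphenyl)ethan-1-ol (racemic, not isolated) | CC(O)(c1cc(OC)c(Cl)cc1OC)c1cc(Cl)c(OCOC)c2c(OC)ccc(OC)c12 | intermediate
12 | 1-chloro-4-{1-[3-chloro-5,8-dimethoxy-4-(methoxymethoxy)naphthalen-1-yl]ethenyl}-2,5-dimethoxybenzene | C=C(c1cc(OC)c(Cl)cc1OC)c1cc(Cl)c(OCOC)c2c(OC)ccc(OC)c12 | intermediate
13 | 6-chloro-8-[1-(4-chloro-3,6-dioxocyclohexa-1,4-dien-1-yl)ethenyl]-5-(methoxymethoxy)naphthalene-1,4-dione | C=C(C1=CC(=O)C(Cl)=CC1=O)c1cc(Cl)c(OCOC)c2C(=O)C=CC(=O)c12 | intermediate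
14 | 6-chloro-8-[1-(4-chloro-3,6-dioxocyclohexa-1,4-dien-1-yl)ethenyl]-5-hydroxynaphthalene-1,4-dione | C=C(C1=CC(=O)C(Cl)=CC1=O)c1cc(Cl)c(O)c2C(=O)C=CC(=O)c12 | intermediate
15 | trimethyl(vinyloxy)silane | C=CO[Si](C)(C)C | starting material
16 | Diels–Alder adduct (isoquinone methide): 3-chloro-8-(3-chloro-4-hydroxy-5,8-dioxo-5,8-dihydronaphthalen-1-yl)-5-[(trimethylsilyl)oxy]-4a,5,6,7-tetrahydronaphthalene-1,4-dione, stereoisomer mixture (not isolated) | O=C1C(Cl)=CC(=O)C2=C(c3cc(Cl)c(O)c4C(=O)C=CC(=O)c34)CCC(O[Si](C)(C)C)C12 | intermediate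
17 | ortho-quinone methide: 3-chloro-8-(3-chloro-4-hydroxy-5,8-dioxo-5,8-dihydronaphthalen-1-yl)-4-hydroxy-5-[(trimethylsilyl)oxy]-6,7-dihydronaphthalen-1(5H)-one (not isolated) | OC1=C2C(O[Si](C)(C)C)CCC(c3cc(Cl)c(O)c4C(=O)C=CC(=O)c34)=C2C(=O)C=C1Cl | intermediate
18 | cage silyl ether: rings A–F closed, ring B enone (C2=C3, C4=O), C2′H2–C3′H2, C4′–OSiMe3 (both epimers), C5–OH, C5′–OH, C6/C6′–Cl, C1 and C1′ as in the target (not isolated) | O=C1c2c(O)c(Cl)cc3c2[C@@]2(Oc4cc(Cl)c(O)c5c4[C@]3(O2)CCC5O[Si](C)(C)C)C=C1 | intermediate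
19 | cage enone diol: as 18 with C4′–OH (both epimers) | O=C1c2c(O)c(Cl)cc3c2[C@@]2(Oc4cc(Cl)c(O)c5c4[C@]3(O2)CCC5O)C=C1 | intermediate
20 | cage enone C5′ silyl ether: as 19 with C5′–OSiMe2t-Bu | O=C1c2c(O)c(Cl)cc3c2[C@@]2(Oc4cc(Cl)c(O[Si](C)(C)C(C)(C)C)c5c4[C@]3(O2)CCC5O)C=C1 | intermediate
21 | ring D ketone: as 20 with C4′=O (not isolated) | O=C1c2c(O)c(Cl)cc3c2[C@@]2(Oc4cc(Cl)c(O[Si](C)(C)C(C)(C)C)c5c4[C@]3(O2)CCC5=O)C=C1 | intermediate
22 | cage bis-enone: ring B enone (C2=C3, C4=O) and ring D enone (C2′=C3′, C4′=O), C5′–OSiMe2t-Bu, C5–OH | O=C1c2c(O)c(Cl)cc3c2[C@@]2(Oc4cc(Cl)c(O[Si](C)(C)C(C)(C)C)c5c4[C@]3(O2)C=CC5=O)C=C1 | intermediate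
23 | ring D allylic alcohol: as 22 with C4′H–OH, OH anti to the C1′–O bridge | O=C1c2c(O)c(Cl)cc3c2[C@@]2(Oc4cc(Cl)c(O[Si](C)(C)C(C)(C)C)c5c4[C@]3(O2)C=C[C@H]5O)C=C1 | intermediate
24 | C4′/C5′ bis(silyl ether): as 23 with C4′–OSiMe2t-Bu | O=C1c2c(O)c(Cl)cc3c2[C@@]2(Oc4cc(Cl)c(O[Si](C)(C)C(C)(C)C)c5c4[C@]3(O2)C=C[C@H]5O[Si](C)(C)C(C)(C)C)C=C1 | intermediate
25 | ring D epoxide: as 24 with C2′/C3′ oxirane, oxygen syn to the C1′–O bridge and anti to C4′–O | O=C1c2c(O)c(Cl)cc3c2[C@@]2(Oc4cc(Cl)c(O[Si](C)(C)C(C)(C)C)c5c4[C@]3(O2)[C@@H]2O[C@@H]2[C@H]5O[Si](C)(C)C(C)(C)C)C=C1 | intermediate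
26 | bis-epoxide bis(silyl ether): as 25 with C2/C3 oxirane, oxygen syn to the C1–O–C1′ oxygen | O=C1c2c(O)c(Cl)cc3c2[C@@]2(Oc4cc(Cl)c(O[Si](C)(C)C(C)(C)C)c5c4[C@]3(O2)[C@@H]2O[C@@H]2[C@H]5O[Si](C)(C)C(C)(C)C)[C@@H]2O[C@H]12 | intermediate
27 | CNP0289684.3: (1S,2R,3S,1′S,2′R,3′R,4′S) in the locants of the overview; both oxirane oxygens syn to the C1–O–C1′ oxygen, C4′–OH anti to the C2′/C3′ oxirane oxygen, C4 ketone, 5-OH, 5′-OH, 6-Cl, 6′-Cl | O=C1c2c(O)c(Cl)cc3c2[C@@]2(Oc4cc(Cl)c(O)c5c4[C@]3(O2)[C@@H]2O[C@@H]2[C@H]5O)[C@@H]2O[C@H]12 | target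

**Step count and risks**

Total steps: 16. Longest linear sequence: 15 steps (from 1 through steps 1–4 and 6–16; step 5 is a one-step side branch).

Steps most likely to fail:

Step 9. The cascade may fail through loss of the C2′ proton and of silanol from 17 (aromatisation of ring D), through Michael addition of 15 to quinone CH positions, or through poor enantiofacial control in the cage closure. The fallback uses known chemistry and sets out from 14. The uncatalysed vinylquinone Diels–Alder reaction with 15 is run in aqueous acetonitrile, so that water intercepts the isoquinone methide at C1′. Mildly acidic work-up should give tetraol F1 (tertiary C1′–OH, ring C hydroquinone, C4′–OH, ring B quinone intact). p-Toluenesulfonic acid in CH2Cl2 over MgSO4 then closes the ketal (C1′–OH onto the C1 carbonyl, C8′–OH onto the hemiketal) to give racemic cage enone diol F2. Preparative chromatography on a chiral stationary phase separates 19 from its enantiomer F3, and the route continues at 19.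

Step 12. The reduction may fail through co-reduction of the ring B ketone or through poor facial selectivity at C4′. The fallback sets out from 22 and epoxidises both enones first (t-BuOOH, DBU) to give bis(epoxy ketone) F4. NaBH4 at −78 °C then reduces the ring D ketone, which is now an α,β-epoxy ketone without a free peri phenol and clearly more electrophilic than the chelated ring B ketone. Attack anti to the oxirane C–O bond is expected, giving cis-epoxy alcohol F5. Mitsunobu inversion with 4-nitrobenzoic acid (PPh3, diisopropyl azodicarboxylate) gives 4-nitrobenzoate F6 with the C4′ configuration of the target. K2CO3 in methanol cleaves the ester and the aryl silyl ether, and the route comes back at 27.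

Step 11. The one-pot oxidation may stall at the hindered ring D ketone, or the aryl silyl ether may be lost in hot DMSO. The fallback sets out from 20: Dess–Martin periodinane gives ketone 21 (isolated in this variant), PhSeCl in ethyl acetate selenenylates C3′ to give α-phenylselanyl ketone F7, and H2O2/pyridine effects selenoxide syn-elimination, which returns to the route at 22.

Further compounds
F1 | step 9 | 6-chloro-8-(3-chloro-1,4,5,8-tetrahydroxy-5,6,7,8-tetrahydronaphthalen-1-yl)-5-hydroxynaphthalene-1,4-dione (stereoisomer mixture) | O=C1C=CC(=O)c2c1c(O)c(Cl)cc2C1(O)CCC(O)c2c(O)c(Cl)cc(O)c12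
F2 | step 9 | racemic cage enone diol (racemate of 19, C4′ epimers) | O=C1c2c(O)c(Cl)cc3c2C2(Oc4cc(Cl)c(O)c5c4C3(O2)CCC5O)C=C1
F3 | step 9 | enantiomer of cage enone diol 19 (separated and discarded) | O=C1c2c(O)c(Cl)cc3c2[C@]2(Oc4cc(Cl)c(O)c5c4[C@@]3(O2)CCC5O)C=C1
F4 | step 12 | bis(epoxy ketone): C2/C3 and C2′/C3′ oxiranes syn to the bridging oxygen, C4=O and C4′=O, C5′–OSiMe2t-Bu, C5–OH | O=C1c2c(O)c(Cl)cc3c2[C@@]2(Oc4cc(Cl)c(O[Si](C)(C)C(C)(C)C)c5c4[C@]3(O2)[C@@H]2O[C@@H]2C5=O)[C@@H]2O[C@H]12
F5 | step 12 | cis-epoxy alcohol: as F4 with C4′H–OH syn to the C2′/C3′ oxirane oxygen (C4′ epimer of the target series) | O=C1c2c(O)c(Cl)cc3c2[C@@]2(Oc4cc(Cl)c(O[Si](C)(C)C(C)(C)C)c5c4[C@]3(O2)[C@@H]2O[C@@H]2[C@@H]5O)[C@@H]2O[C@H]12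
F6 | step 12 | C4′ 4-nitrobenzoate with inverted (target) C4′ configuration, C5′–OSiMe2t-Bu | O=C1c2c(O)c(Cl)cc3c2[C@@]2(Oc4cc(Cl)c(O[Si](C)(C)C(C)(C)C)c5c4[C@]3(O2)[C@@H]2O[C@@H]2[C@H]5OC(=O)c2ccc(cc2)[N+](=O)[O-])[C@@H]2O[C@H]12
F7 | step 11 | C3′-phenylselanyl ring D ketone (C3′ epimers) | O=C1c2c(O)c(Cl)cc3c2[C@@]2(Oc4cc(Cl)c(O[Si](C)(C)C(C)(C)C)c5c4[C@]3(O2)CC([Se]c2ccccc2)C5=O)C=C1
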